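**Plan**
- Retrosynthesis: the two MOM ethers and the enone Cα=Cβ bond are cut first (Claisen–Schmidt), giving acetophenone 7 and aldehyde 8. The C3 carbinol is traced back to ketone 6. The C4–C4a bond of the pyran ring is then cut, unravelling 6 to aryl 1,1-dimethylpropargyl ether 4, and the O1–C2 bond is cut to phenol 2 and chloroalkyne 3.
- Forward: ring A is bought complete. The 4'-OH is masked, the chelated 2'-OH is given the C5 alkyne unit, the pyranone ring is closed by C4–C4a bond formation, the ketone is reduced, the chalcone arm is added, and both MOM groups are removed together.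
- Enabling feature: O1 sits on C8a of the phloroglucinol-type ring A. The only free ortho carbon, C4a, lies between O1 and the C5 oxygen and para to the C7 methoxy, so it is strongly nucleophilic, while the C8 acetyl blocks the other ortho site. C3 and C4 map onto the two carbons of a terminal alkyne, so gold-catalysed N-oxide oxidation turns the alkyne terminus into an electrophilic alpha-oxo carbene that installs the C3 oxygen and the C4–C4a bond in one event.
- Stereochemistry: the only stereocentre, C3 (S), comes from a CBS reduction of prochiral chroman-3-one 6 (reagent control, C2 quaternary carbon versus C4 methylene). The E-alkene is the thermodynamic outcome of the aldol condensation.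

Key step: step 3

Remark: C3 of the target is read as (S); compounds 1, 3 and 8 are taken as catalogue materials.

Step 1
Reactants: 1 2',4'-dihydroxy-6'-methoxyacetophenone
Product: 2 2'-hydroxy-6'-methoxy-4'-(methoxymethoxy)acetophenone
Conditions: MOMCl (1.1 equiv), K2CO3, acetone, 0 °C to rt
Reagents that add atoms: chloromethyl methyl ether (MOMCl), COCCl
Why: Williamson-type MOM etherification is expected at the 4'-OH alone, because it is the more acidic and accessible phenol whereas the 2'-OH is held in a hydrogen bond to the acetyl carbonyl.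

Step 2
Reactants: 2 2'-hydroxy-6'-methoxy-4'-(methoxymethoxy)acetophenone; 3 3-chloro-3-methylbut-1-yne
Product: 4 2'-methoxy-4'-(methoxymethoxy)-6'-[(2-methylbut-3-yn-2-yl)oxy]acetophenone
Conditions: 3 (2 equiv), DBU (2.2 equiv), CuCl2·2H2O (2 mol %), MeCN, 0 °C to rt
Reagents that add atoms: none
Why: Copper-catalysed propargylic etherification of a phenol with a tertiary propargylic chloride, in which DBU fully deprotonates the chelated ortho-acyl phenol and the copper catalyst activates the tertiary propargylic centre so that O-alkylation should proceed at low temperature, well below the onset of Claisen rearrangement; no stereocentre arises.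

Step 3
Reactants: 4 2'-methoxy-4'-(methoxymethoxy)-6'-[(2-methylbut-3-yn-2-yl)oxy]acetophenone
Product: 6 8-acetyl-7-methoxy-5-(methoxymethoxy)-2,2-dimethylchroman-3-one, via alpha-oxo gold carbene 5 (not isolated)
Conditions: (Me4tBuXPhos)AuNTf2 (5 mol %; Me4tBuXPhos = 2-di-tert-butylphosphino-3,4,5,6-tetramethyl-2',4',6'-triisopropylbiphenyl), 2,6-dichloropyridine N-oxide (1.5 equiv), 1,2-dichloroethane, rt
Reagents that add atoms: 2,6-dichloropyridine N-oxide, [O-][n+]1c(Cl)cccc1Cl
Why: The cationic monovalent gold complex activates the terminal alkyne, the N-oxide oxygen adds to the internal alkyne carbon and N–O heterolysis expels 2,6-dichloropyridine to leave alpha-oxo gold carbene 5 at the former terminal carbon, which reverses the polarity of the normally nucleophilic alkyne terminus. The electrophilic carbene carbon should then be attacked by C4a of ring A, and rearomatisation with protodeauration delivers the C4 methylene; the closest known reaction type is the gold-catalysed oxidative cyclisation of aryl propargyl ethers to chroman-3-ones. The pyranone ring closes in a six-membered Friedel–Crafts mode (formally 6-exo-trig on the Au=C carbon), assisted by the gem-dimethyl (Thorpe–Ingold) effect. No stereocentre is formed; C3 emerges as a prochiral ketone for step 4. Regioselectivity is fixed because the acetyl group occupies the other ortho position, and selectivity for oxygen transfer over 6-endo hydroarylation or double oxidation rests on the bulky biaryl phosphine, the excess of hindered N-oxide and the fast intramolecular capture by the electron-rich arene, while the acid-free conditions spare the MOM acetal.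

Step 4
Reactants: 6 8-acetyl-7-methoxy-5-(methoxymethoxy)-2,2-dimethylchroman-3-one
Product: 7 1-[(3S)-3-hydroxy-7-methoxy-5-(methoxymethoxy)-2,2-dimethyl-3,4-dihydro-2H-chromen-8-yl]ethan-1-one
Conditions: (R)-2-methyl-CBS-oxazaborolidine (15 mol %), BH3·SMe2 (0.7 equiv), THF, −20 °C, slow addition of 6; MeOH quench, aqueous work-up
Reagents that add atoms: none
Why: Corey–Bakshi–Shibata reduction in which the ketone should bind the catalyst boron anti to the bulky C2 quaternary carbon, so that the (R)-catalyst delivers hydride to the face giving the (3S)-carbinol, while the di-ortho-alkoxy aryl methyl ketone is far less electrophilic than the alpha-alkoxy ring ketone and should survive a sub-stoichiometric charge of borane.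

Step 5
Reactants: 7 1-[(3S)-3-hydroxy-7-methoxy-5-(methoxymethoxy)-2,2-dimethyl-3,4-dihydro-2H-chromen-8-yl]ethan-1-one; 8 4-(methoxymethoxy)benzaldehyde
Product: 10 (2E)-1-[(3S)-3-hydroxy-7-methoxy-5-(methoxymethoxy)-2,2-dimethyl-3,4-dihydro-2H-chromen-8-yl]-3-[4-(methoxymethoxy)phenyl]prop-2-en-1-one, via aldol adduct 9 (not isolated)
Conditions: KOH (50% aq, 5 equiv), EtOH, 0 °C to rt
Reagents that add atoms: none
Why: Claisen–Schmidt condensation in which the acetyl methyl is the only acidic C–H site, the aldehyde cannot enolise, and E1cB dehydration of aldol 9 should give the thermodynamically favoured E-enone, while the C3 carbinol (not alpha to a carbonyl) and the MOM ethers are inert to aqueous-alcoholic KOH.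

Step 6
Reactants: 10 (2E)-1-[(3S)-3-hydroxy-7-methoxy-5-(methoxymethoxy)-2,2-dimethyl-3,4-dihydro-2H-chromen-8-yl]-3-[4-(methoxymethoxy)phenyl]prop-2-en-1-one
Product: 11 (2E)-1-[(3S)-3,5-dihydroxy-7-methoxy-2,2-dimethyl-3,4-dihydro-2H-chromen-8-yl]-3-(4-hydroxyphenyl)prop-2-en-1-one
Conditions: 3 M HCl (aq)/MeOH, 50 °C
Reagents that add atoms: none
Why: Acid-catalysed transacetalisation should remove both MOM groups as dimethoxymethane, the cyclic tertiary alkyl aryl ether, the secondary alcohol and the E-enone being stable to dilute methanolic HCl, and with O-2' locked in the pyran ring no chalcone-to-flavanone cyclisation can occur.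

**Compound list**
1 | 2',4'-dihydroxy-6'-methoxyacetophenone [1-(2,4-dihydroxy-6-methoxyphenyl)ethan-1-one] | CC(=O)c1c(O)cc(O)cc1OC | starting material
2 | 2'-hydroxy-6'-methoxy-4'-(methoxymethoxy)acetophenone | CC(=O)c1c(O)cc(OCOC)cc1OC | intermediate
3 | 3-chloro-3-methylbut-1-yne | CC(C)(Cl)C#C | starting material
4 | 2'-methoxy-4'-(methoxymethoxy)-6'-[(2-methylbut-3-yn-2-yl)oxy]acetophenone | CC(=O)c1c(OC(C)(C)C#C)cc(OCOC)cc1OC | intermediate
5 | alpha-oxo gold carbene [(Me4tBuXPhos)Au=CH–C(=O)–C(CH3)2–OAr]NTf2, Ar = 2-acetyl-3-methoxy-5-(methoxymethoxy)phenyl (not isolated) | CC(=O)c1c(OC(C)(C)C(=O)C=[Au][P+](C(C)(C)C)(C(C)(C)C)c2c(C)c(C)c(C)c(C)c2-c3c(C(C)C)cc(C(C)C)cc3C(C)C)cc(OCOC)cc1OC.[N-](S(=O)(=O)C(F)(F)F)S(=O)(=O)C(F)(F)F | intermediate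
6 | 8-acetyl-7-methoxy-5-(methoxymethoxy)-2,2-dimethylchroman-3-one | COc1cc(OCOC)c2c(c1C(C)=O)OC(C)(C)C(=O)C2 | intermediate
7 | 1-[(3S)-3-hydroxy-7-methoxy-5-(methoxymethoxy)-2,2-dimethyl-3,4-dihydro-2H-chromen-8-yl]ethan-1-one | COc1cc(OCOC)c2c(c1C(C)=O)OC(C)(C)[C@@H](O)C2 | intermediate
8 | 4-(methoxymethoxy)benzaldehyde | COCOc1ccc(C=O)cc1 | starting material
9 | 3-hydroxy-1-[(3S)-3-hydroxy-7-methoxy-5-(methoxymethoxy)-2,2-dimethyl-3,4-dihydro-2H-chromen-8-yl]-3-[4-(methoxymethoxy)phenyl]propan-1-one, both carbinol epimers (not isolated) | COc1cc(OCOC)c2c(c1C(=O)CC(O)c1ccc(OCOC)cc1)OC(C)(C)[C@@H](O)C2 | intermediate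
10 | (2E)-1-[(3S)-3-hydroxy-7-methoxy-5-(methoxymethoxy)-2,2-dimethyl-3,4-dihydro-2H-chromen-8-yl]-3-[4-(methoxymethoxy)phenyl]prop-2-en-1-one | COc1cc(OCOC)c2c(c1C(=O)/C=C/c1ccc(OCOC)cc1)OC(C)(C)[C@@H](O)C2 | intermediate
11 | (2E)-1-[(3S)-3,5-dihydroxy-7-methoxy-2,2-dimethyl-3,4-dihydro-2H-chromen-8-yl]-3-(4-hydroxyphenyl)prop-2-en-1-one | COc1cc(O)c2c(c1C(=O)/C=C/c1ccc(O)cc1)OC(C)(C)[C@@H](O)C2 | target

**Totals**
Total step count: 6. Longest linear sequence: 6 steps (1 to 11).

**Steps most likely to fail**

Step 3 (key step). The risk is that gold-catalysed 6-endo hydroarylation of the alkyne by the electron-rich arene outruns oxygen transfer, or that the carbene is oxidised a second time before ring closure. The fallback sets out from 4 and comes back at 7, replacing steps 3 and 4. Heating 4 in N,N-diethylaniline at about 185 °C should bring about the aromatic propargyl Claisen rearrangement, 1,5-hydrogen shift and oxa-6π electrocyclisation to give 1-[7-methoxy-5-(methoxymethoxy)-2,2-dimethyl-2H-chromen-8-yl]ethan-1-one F1. Jacobsen–Katsuki epoxidation with (S,S)-(salen)MnCl, the chloride of trivalent manganese with (S,S)-N,N'-bis(3,5-di-tert-butylsalicylidene)cyclohexane-1,2-diamine, together with NaOCl and 4-phenylpyridine N-oxide in CH2Cl2 at 0 °C, is expected to give (3S,4S)-8-acetyl-3,4-epoxy-7-methoxy-5-(methoxymethoxy)-2,2-dimethylchromane F2. Hydrogenolysis of its benzylic C4–O bond (H2, Pd/C, EtOAc, rt) should then give 7 with C3 untouched.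

Step 2. The risk is slow O-alkylation of the hydrogen-bonded, ortho-acylated phenoxide at a tertiary centre, so that elimination of the chloroalkyne or C-propargylation of the ring takes over. The fallback sets out from 2 and comes back at 6, replacing steps 2 and 3 by a carbenoid C–H insertion that makes the same C4–C4a bond. O-Alkylation of 2 with ethyl 2-bromo-2-methylpropanoate (Cs2CO3, DMF, 60 °C) should give ethyl 2-[2-acetyl-3-methoxy-5-(methoxymethoxy)phenoxy]-2-methylpropanoate F3. Saponification (LiOH, THF/H2O) should give 2-[2-acetyl-3-methoxy-5-(methoxymethoxy)phenoxy]-2-methylpropanoic acid F4. Activation with isobutyl chloroformate and N-methylmorpholine (THF, −15 °C) should give the mixed isobutyl carbonic anhydride F5, which with diazomethane (Et2O, 0 °C) should give 3-[2-acetyl-3-methoxy-5-(methoxymethoxy)phenoxy]-1-diazo-3-methylbutan-2-one F6. Rh2(OAc)4 (1 mol %) in CH2Cl2 at rt should then effect intramolecular aromatic C–H insertion of the rhodium carbenoid at the free ortho carbon to give 6.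

Step 4. The risk is poor facial selectivity on a ketone whose two alpha-carbons are both ring carbons, or competing reduction of the aryl methyl ketone. The fallback sets out from 6 and comes back at 7. NaBH4 (MeOH, −78 °C) should reduce only the more electrophilic ring ketone to racemic 1-[3-hydroxy-7-methoxy-5-(methoxymethoxy)-2,2-dimethyl-3,4-dihydro-2H-chromen-8-yl]ethan-1-one F7. Lipase-catalysed kinetic resolution (immobilised Candida antarctica lipase B, vinyl acetate, MTBE, 40 °C) is expected by the Kazlauskas rule to acetylate the (R)-enantiomer to (3R)-8-acetyl-7-methoxy-5-(methoxymethoxy)-2,2-dimethyl-3,4-dihydro-2H-chromen-3-yl acetate F8 and leave the (S)-alcohol 7, which would be separated by chromatography.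

**Further compounds**
F1 | step 3 | 1-[7-methoxy-5-(methoxymethoxy)-2,2-dimethyl-2H-chromen-8-yl]ethan-1-one | COc1cc(OCOC)c2c(c1C(C)=O)OC(C)(C)C=C2
F2 | step 3 | (3S,4S)-8-acetyl-3,4-epoxy-7-methoxy-5-(methoxymethoxy)-2,2-dimethylchromane | COc1cc(OCOC)c2c(c1C(C)=O)OC(C)(C)[C@H]3O[C@@H]23
F3 | step 2 | ethyl 2-[2-acetyl-3-methoxy-5-(methoxymethoxy)phenoxy]-2-methylpropanoate | CCOC(=O)C(C)(C)Oc1cc(OCOC)cc(OC)c1C(C)=O
F4 | step 2 | 2-[2-acetyl-3-methoxy-5-(methoxymethoxy)phenoxy]-2-methylpropanoic acid | OC(=O)C(C)(C)Oc1cc(OCOC)cc(OC)c1C(C)=O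
F5 | step 2 | 2-[2-acetyl-3-methoxy-5-(methoxymethoxy)phenoxy]-2-methylpropanoic isobutyl carbonic anhydride | CC(C)COC(=O)OC(=O)C(C)(C)Oc1cc(OCOC)cc(OC)c1C(C)=O
F6 | step 2 | 3-[2-acetyl-3-methoxy-5-(methoxymethoxy)phenoxy]-1-diazo-3-methylbutan-2-one | [N-]=[N+]=CC(=O)C(C)(C)Oc1cc(OCOC)cc(OC)c1C(C)=O
F7 | step 4 | racemic 1-[3-hydroxy-7-methoxy-5-(methoxymethoxy)-2,2-dimethyl-3,4-dihydro-2H-chromen-8-yl]ethan-1-one | COc1cc(OCOC)c2c(c1C(C)=O)OC(C)(C)C(O)C2
F8 | step 4 | (3R)-8-acetyl-7-methoxy-5-(methoxymethoxy)-2,2-dimethyl-3,4-dihydro-2H-chromen-3-yl acetate | COc1cc(OCOC)c2c(c1C(C)=O)OC(C)(C)[C@H](OC(C)=O)C2
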